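**Retrosynthetic overview**

1. The target is released by fluoride desilylation, in the flask of the key step, of an N,O-bis(triisopropylsilyl) annulation product in which every carbon is already in place.
2. Key disconnection: ring C, the cyclohexadienone (C1' = C=O, C2' = carbon bound to C3 of the lactam, C3' = C–OH, C4' = CH, C5' = C–Me, C6' = C(prenyl)2), is cut across C1'–C2' and C3'–C4'. This gives 3-methyl-4,4-diprenylcyclobutenone (a masked vinylketene supplying C1', C4', C5', C6') and an enantiopure siloxyalkyne (C2', C3'); forward, a formal (4+2) vinylketene–ynol ether annulation.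
3. Enabling feature: ring C is a 6,6-disubstituted cyclohexa-2,4-dienone with oxygen on C1' and C3' flanking C2'. C1'=O is a former ketene carbonyl, the C3' oxygen a former ynol ether oxygen, and the quaternary C6' next to C1' is the terminus at which a dienylketene 6π closure cannot be followed by aromatisation.
4. The siloxyalkyne comes from (R)-3-ethynyl-4-methoxyisoindolin-1-one, made by auxiliary-controlled ethynyl addition to the N-sulfinyl imine of methyl 2-formyl-3-methoxybenzoate (sets the only stereocentre). The cyclobutenone comes from diprenylketene and ethoxyacetylene, ultimately from diethyl malonate and prenyl bromide.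
5. Ring order: ring A (benzene) is bought; a temporary cyclobutenone is made in step 3; ring B (lactam) closes in step 7; ring C closes last, in step 9.

Key step: step 9

Assumption: methyl 2-formyl-3-methoxybenzoate, ethoxyacetylene (hexane solution) and (S)-tert-butanesulfinamide are treated as purchasable, and the silylation in step 8 is taken to occur on the lactam nitrogen as well as on the ynolate oxygen.

**Route**

Step 1
Reactants: 1 diethyl malonate; 2 prenyl bromide (1-bromo-3-methylbut-2-ene, 2.3 equiv)
Product: 3 diethyl 2,2-bis(3-methylbut-2-en-1-yl)malonate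
Conditions: NaH (2.4 equiv), THF/DMF, 0 °C → rt
Reagents that add atoms: none
Why: Twofold SN2 C-alkylation of the malonate enolate by a reactive primary allylic bromide (malonic ester synthesis) should install both prenyl groups on the same carbon.

Step 2
Reactants: 3 diethyl 2,2-bis(3-methylbut-2-en-1-yl)malonate
Product: 5 5-methyl-2-(3-methylbut-2-en-1-yl)hex-4-enoic acid, via diprenylmalonic acid 4 (not isolated)
Conditions: KOH, EtOH/H2O, reflux; cold 1 M HCl to pH 2, extraction; pyridine, 115 °C
Reagents that add atoms: potassium hydroxide, [K+].[OH-]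
Why: Saponification followed by thermal decarboxylation of the geminal diacid (malonic acid synthesis) should give the acid, the basic pyridine medium keeping the carboxyl group from cyclising onto the prenyl double bonds.

Step 3
Reactants: 5 5-methyl-2-(3-methylbut-2-en-1-yl)hex-4-enoic acid; 6 ethoxyacetylene (ethoxyethyne, 2 equiv)
Product: 9 3-ethoxy-4,4-bis(3-methylbut-2-en-1-yl)cyclobut-2-en-1-one, via acid chloride 7 (not isolated), via diprenylketene 8 (not isolated)
Conditions: (COCl)2, DMF (cat.), CH2Cl2, 0 °C → rt, evaporate; 6, Et3N, MeCN, rt → 45 °C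
Reagents that add atoms: none
Why: Dehydrochlorination of the acid chloride should give the disubstituted ketene, which undergoes the known regioselective ketene–alkoxyalkyne [2+2] cycloaddition (ketene carbonyl carbon to the alkyne CH); the one-carbon tether rules out intramolecular capture by the prenyl alkenes.

Step 4
Reactants: 9 3-ethoxy-4,4-bis(3-methylbut-2-en-1-yl)cyclobut-2-en-1-one
Product: 11 3-methyl-4,4-bis(3-methylbut-2-en-1-yl)cyclobut-2-en-1-one, via cyclobutenol 10 (not isolated)
Conditions: MeLi, Et2O, −78 °C; 1 M aq HCl, THF, 0 °C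
Reagents that add atoms: methyllithium, [Li]C
Why: 1,2-Addition of MeLi to the vinylogous ester carbonyl and acid hydrolysis with allylic transposition (Stork–Danheiser-type carbonyl transposition) should place the methyl group on the enone β-carbon and the quaternary carbon next to the new carbonyl.

Step 5
Reactants: 12 methyl 2-formyl-3-methoxybenzoate; 13 (S)-2-methylpropane-2-sulfinamide
Product: 14 methyl 2-[(E)-{[(S)-tert-butylsulfinyl]imino}methyl]-3-methoxybenzoate
Conditions: CuSO4 (anhydrous, 2 equiv), CH2Cl2, rt
Reagents that add atoms: none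
Why: Ellman condensation of an aldehyde with the sulfinamide should give the E aldimine, CuSO4 as water scavenger avoiding the ester exchange that a titanium alkoxide could cause.

Step 6
Reactants: 14 methyl 2-[(E)-{[(S)-tert-butylsulfinyl]imino}methyl]-3-methoxybenzoate
Product: 15 methyl 2-[(1R)-1-{[(S)-tert-butylsulfinyl]amino}prop-2-yn-1-yl]-3-methoxybenzoate
Conditions: HC≡CMgBr (0.5 M in THF, 2 equiv), CH2Cl2, −78 → −40 °C; H2O
Reagents that add atoms: ethynylmagnesium bromide, C#C[Mg]Br
Why: Ellman-type alkynyl Grignard addition in a non-coordinating solvent is expected to pass through the six-membered chair transition state with magnesium bound to the sulfinyl oxygen, and with the (S)-sulfinyl group this model delivers the ethynyl group to the face that gives the (R)-configured carbon, the only stereocentre of the target.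

Step 7
Reactants: 15 methyl 2-[(1R)-1-{[(S)-tert-butylsulfinyl]amino}prop-2-yn-1-yl]-3-methoxybenzoate
Product: 17 (3R)-3-ethynyl-4-methoxy-2,3-dihydro-1H-isoindol-1-one, via amine hydrochloride 16 (not isolated)
Conditions: HCl (4 M in dioxane), MeOH, 0 °C → rt; Et3N, MeOH, rt
Reagents that add atoms: none
Why: Acidic methanolysis of the N–S bond and, on neutralisation, five-membered lactamisation of the free amine onto the ortho ester should close ring B, the weak base leaving the propargylic C–H untouched.

Step 8
Reactants: 17 (3R)-3-ethynyl-4-methoxy-2,3-dihydro-1H-isoindol-1-one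
Product: 19 (3R)-4-methoxy-2-(triisopropylsilyl)-3-{[(triisopropylsilyl)oxy]ethynyl}-2,3-dihydro-1H-isoindol-1-one, via dilithium ynolate 18 (not isolated)
Conditions: LiN(SiMe3)2 (2.2 equiv), THF, −78 °C; LiOOt-Bu (from t-BuOOH and LiN(SiMe3)2, 1.2 equiv), −78 → 0 °C; i-Pr3SiOTf (2.5 equiv), −78 → 0 °C
Reagents that add atoms: tert-butyl hydroperoxide, CC(C)(C)OO; triisopropylsilyl trifluoromethanesulfonate, CC(C)[Si](OS(=O)(=O)C(F)(F)F)(C(C)C)C(C)C
Why: Oxidation of a lithium acetylide by lithium tert-butyl peroxide to the lithium ynolate and O-silylation is the standard route from terminal alkynes to siloxyalkynes; prior N-deprotonation of the lactam should make C3–H non-acidic so that the stereocentre survives, and silylation of the lactamate masks the N–H for the next step.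

Step 9
Reactants: 11 3-methyl-4,4-bis(3-methylbut-2-en-1-yl)cyclobut-2-en-1-one; 19 (3R)-4-methoxy-2-(triisopropylsilyl)-3-{[(triisopropylsilyl)oxy]ethynyl}-2,3-dihydro-1H-isoindol-1-one
Product: 24 (3S)-3-[2-hydroxy-4-methyl-5,5-bis(3-methylbut-2-en-1-yl)-6-oxocyclohexa-1,3-dien-1-yl]-4-methoxy-2,3-dihydro-1H-isoindol-1-one, via vinylketene 20 (not isolated), via alkenylcyclobutenone 21 (not isolated), via dienylketene 22 (not isolated), via bis-silyl dienone 23 (not isolated)
Conditions: toluene (1 M, 11 and 19 equimolar), argon, sealed tube, 80 → 100 °C; then cool, THF, Bu4NF (2.5 equiv), AcOH (2.5 equiv), 0 °C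
Reagents that add atoms: none
Why: Proposed new method: heating should open cyclobutenone 11 (4π electrocyclic, reversible) to vinylketene 20, whose ketene C=C adds in a regioselective [2+2] cycloaddition across the electron-rich triple bond of 19 (ketene carbonyl carbon to the nucleophilic alkyne carbon that carries the lactam, ketene α-carbon to the oxygen-bearing alkyne carbon), so that the C1'–C2' and the C3'–C4' bonds of ring C are both made in this ring-closing event; 4π opening of the resulting alkenylcyclobutenone 21 to dienylketene 22 and 6π electrocyclisation onto the diprenylated terminus (re-forming C1'–C6') then complete the six-membered ring as 23. The closest known reaction type is the Danheiser benzannulation of cyclobutenones with siloxyalkynes, which gives resorcinol monosilyl ethers; what is new is the fully substituted C6', which leaves the 6π product no hydrogen to lose, so the cascade should stop at the 6,6-disubstituted cyclohexa-2,4-dienone, the thermal closure of such dienylketenes being the known reverse of the photochemical ring opening of these dienones. Modes of closure: the temporary four-membered ring by [2+2] cycloaddition, ring C by thermal disrotatory 6π electrocyclisation, overall a formal (4+2) annulation in which the alkyne is inserted between C1' and C4'. No stereocentre is created (the sp3 carbon of 21 is erased on ring opening), and C3 of the lactam is a spectator under the neutral, base-free thermal conditions. The selectivity needed is regiochemical (oxygen on C3', lactam on C2') and is secured by the polarisation of the ynol ether; the chief competitor, a unimolecular [1,5]-hydrogen shift of 20 to a dienal, should be outrun by bimolecular capture at high concentration, and the temperature is held at or below 100 °C to spare the product from Cope or retro-Claisen shifts of its prenyl groups. Because the silyl dienol ether and the N-silyl lactam of 23 are hydrolytically labile, 23 is not isolated but treated in the same flask with acetic acid-buffered Bu4NF, which should cleave the Si–O and Si–N bonds to release the enol and the N–H of 24, the buffer keeping the vinylogous acid protonated so that base-induced retro-Mannich-type loss of configuration at C3 is avoided.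

**Compound list**

1 | diethyl malonate | CCOC(=O)CC(=O)OCC | starting material
2 | prenyl bromide (1-bromo-3-methylbut-2-ene) | CC(C)=CCBr | starting material
3 | diethyl 2,2-bis(3-methylbut-2-en-1-yl)malonate | CCOC(=O)C(CC=C(C)C)(CC=C(C)C)C(=O)OCC | intermediate
4 | 2,2-bis(3-methylbut-2-en-1-yl)malonic acid | OC(=O)C(CC=C(C)C)(CC=C(C)C)C(=O)O | intermediate
5 | 5-methyl-2-(3-methylbut-2-en-1-yl)hex-4-enoic acid | OC(=O)C(CC=C(C)C)CC=C(C)C | intermediate
6 | ethoxyacetylene (ethoxyethyne) | CCOC#C | starting material
7 | 5-methyl-2-(3-methylbut-2-en-1-yl)hex-4-enoyl chloride | ClC(=O)C(CC=C(C)C)CC=C(C)C | intermediate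
8 | 5-methyl-2-(3-methylbut-2-en-1-yl)hexa-1,4-dien-1-one (diprenylketene) | O=C=C(CC=C(C)C)CC=C(C)C | intermediate
9 | 3-ethoxy-4,4-bis(3-methylbut-2-en-1-yl)cyclobut-2-en-1-one | CCOC1=CC(=O)C1(CC=C(C)C)CC=C(C)C | intermediate
10 | 3-ethoxy-1-methyl-4,4-bis(3-methylbut-2-en-1-yl)cyclobut-2-en-1-ol (racemic) | CCOC1=CC(C)(O)C1(CC=C(C)C)CC=C(C)C | intermediate
11 | 3-methyl-4,4-bis(3-methylbut-2-en-1-yl)cyclobut-2-en-1-one | CC1=CC(=O)C1(CC=C(C)C)CC=C(C)C | intermediate
12 | methyl 2-formyl-3-methoxybenzoate | COC(=O)c1cccc(OC)c1C=O | starting material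
13 | (S)-2-methylpropane-2-sulfinamide | CC(C)(C)[S@](=O)N | starting material
14 | methyl 2-[(E)-{[(S)-tert-butylsulfinyl]imino}methyl]-3-methoxybenzoate | COC(=O)c1cccc(OC)c1/C=N/[S@@](=O)C(C)(C)C | intermediate
15 | methyl 2-[(1R)-1-{[(S)-tert-butylsulfinyl]amino}prop-2-yn-1-yl]-3-methoxybenzoate | COC(=O)c1cccc(OC)c1[C@@H](C#C)N[S@@](=O)C(C)(C)C | intermediate
16 | methyl 2-[(1R)-1-aminoprop-2-yn-1-yl]-3-methoxybenzoate hydrochloride | COC(=O)c1cccc(OC)c1[C@@H](C#C)[NH3+].[Cl-] | intermediate
17 | (3R)-3-ethynyl-4-methoxy-2,3-dihydro-1H-isoindol-1-one | COc1cccc2c1[C@@H](C#C)NC2=O | intermediate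
18 | dilithium salt of 17 oxidised at the alkyne terminus (lithium ynolate, lithium lactamate; 3R) | COc1cccc2c1[C@@H](C#C[O-])[N-]C2=O.[Li+].[Li+] | intermediate
19 | (3R)-4-methoxy-2-(triisopropylsilyl)-3-{[(triisopropylsilyl)oxy]ethynyl}-2,3-dihydro-1H-isoindol-1-one | COc1cccc2c1[C@@H](C#CO[Si](C(C)C)(C(C)C)C(C)C)N([Si](C(C)C)(C(C)C)C(C)C)C2=O | intermediate
20 | 3,7-dimethyl-4-(3-methylbut-2-en-1-yl)octa-1,3,6-trien-1-one (vinylketene) | O=C=CC(C)=C(CC=C(C)C)CC=C(C)C | intermediate
21 | (3S)-4-methoxy-3-{3-[6-methyl-3-(3-methylbut-2-en-1-yl)hepta-2,5-dien-2-yl]-4-oxo-2-[(triisopropylsilyl)oxy]cyclobut-1-en-1-yl}-2-(triisopropylsilyl)-2,3-dihydro-1H-isoindol-1-one (both epimers at the cyclobutenone sp3 carbon) | COc1cccc2c1[C@@H](C1=C(O[Si](C(C)C)(C(C)C)C(C)C)C(C(C)=C(CC=C(C)C)CC=C(C)C)C1=O)N([Si](C(C)C)(C(C)C)C(C)C)C2=O | intermediate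
22 | (3S)-3-{5,9-dimethyl-6-(3-methylbut-2-en-1-yl)-1-oxo-3-[(triisopropylsilyl)oxy]deca-1,3,5,8-tetraen-2-yl}-4-methoxy-2-(triisopropylsilyl)-2,3-dihydro-1H-isoindol-1-one (dienylketene) | COc1cccc2c1[C@@H](C(=C=O)C(O[Si](C(C)C)(C(C)C)C(C)C)=CC(C)=C(CC=C(C)C)CC=C(C)C)N([Si](C(C)C)(C(C)C)C(C)C)C2=O | intermediate
23 | (3S)-4-methoxy-3-{4-methyl-5,5-bis(3-methylbut-2-en-1-yl)-6-oxo-2-[(triisopropylsilyl)oxy]cyclohexa-1,3-dien-1-yl}-2-(triisopropylsilyl)-2,3-dihydro-1H-isoindol-1-one | COc1cccc2c1[C@@H](C1=C(O[Si](C(C)C)(C(C)C)C(C)C)C=C(C)C(CC=C(C)C)(CC=C(C)C)C1=O)N([Si](C(C)C)(C(C)C)C(C)C)C2=O | intermediate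
24 | (3S)-3-[2-hydroxy-4-methyl-5,5-bis(3-methylbut-2-en-1-yl)-6-oxocyclohexa-1,3-dien-1-yl]-4-methoxy-2,3-dihydro-1H-isoindol-1-one | COc1cccc2c1[C@@H](C1=C(O)C=C(C)C(CC=C(C)C)(CC=C(C)C)C1=O)NC2=O | target

**Step count and risks**

Total step count: 9. Longest linear sequence: 5 steps (1 → 2 → 3 → 4 → 9, or 5 → 6 → 7 → 8 → 9).

Steps most likely to fail:

1. Step 9 (bears the label). What may go wrong: a [1,5]-hydrogen shift of the vinylketene before it is captured, slow [2+2] cycloaddition at the hindered alkyne carbon, or thermal Cope/retro-Claisen migration of a prenyl group in the annulation product. Fallback with known chemistry, setting out from 19 and coming back at 24: purchasable 5-methylhex-4-enoic acid would be taken through the operations of steps 3 and 4 [(COCl)2; Et3N, 6; then MeLi; aq HCl] to 3-ethoxy-4-(3-methylbut-2-en-1-yl)cyclobut-2-en-1-one F1 and then to 3-methyl-4-(3-methylbut-2-en-1-yl)cyclobut-2-en-1-one F2. Heating F2 with 19 (toluene, 80 °C) is the Danheiser benzannulation in its established aromatising form, with the same regiochemistry, and should give (3S)-3-{2-hydroxy-4-methyl-3-(3-methylbut-2-en-1-yl)-6-[(triisopropylsilyl)oxy]phenyl}-4-methoxy-2-(triisopropylsilyl)-2,3-dihydro-1H-isoindol-1-one F3. Dearomative ortho C-prenylation of its lithium phenoxide (LiN(SiMe3)2, toluene, 0 °C, then 2) should then occur at the ortho carbon that already carries a prenyl group, since the lithium counter-ion in a non-polar solvent favours ortho attack, the other ortho carbon is blocked by the lactam and the second oxygen is silylated. This installs the quaternary carbon and gives 23, which Bu4NF/AcOH (THF, 0 °C) would desilylate to 24.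

2. Step 8. What may go wrong: incomplete oxygen transfer to the acetylide, or deprotonation at C3 under the strongly basic conditions with loss of configuration. Fallback setting out from 14 and coming back at 24: (ethoxyethynyl)magnesium bromide (from 6 and EtMgBr) would be added to 14 in CH2Cl2 under the conditions of step 6 to give methyl 2-[(1R)-3-ethoxy-1-{[(S)-tert-butylsulfinyl]amino}prop-2-yn-1-yl]-3-methoxybenzoate F4, so that the ynol ether oxygen is carried in by the nucleophile and no acetylide oxidation is needed. F4 and 11 under the thermal conditions of step 9 (1-alkoxyalkynes being the classical partners of cyclobutenones) would give methyl 2-[(S)-{[(S)-tert-butylsulfinyl]amino}[2-ethoxy-4-methyl-5,5-bis(3-methylbut-2-en-1-yl)-6-oxocyclohexa-1,3-dien-1-yl]methyl]-3-methoxybenzoate F5. Dilute aqueous HCl in MeOH (N–S cleavage and hydrolysis of the ethyl vinylogous ester) followed by Et3N (lactamisation) would then lead directly to 24.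

3. Step 6. What may go wrong: poor or reversed facial selectivity because the ortho ester competes with the sulfinyl oxygen for magnesium, or attack of the Grignard reagent on the ester. Fallback setting out from 12 and coming back at 17: a copper-catalysed enantioselective three-component alkynylation–lactamisation of 12 with 4-methoxyaniline and (trimethylsilyl)acetylene would replace the auxiliary by a catalyst. Conditions: Cu(MeCN)4PF6 (monovalent copper), the enantiomer of the i-Pr-pybox-diPh ligand that delivers the required configuration, CHCl3, rt → 40 °C. This should give (3S)-4-methoxy-2-(4-methoxyphenyl)-3-[(trimethylsilyl)ethynyl]-2,3-dihydro-1H-isoindol-1-one F6 (same spatial arrangement as in 17; the descriptor changes with the silyl group). Oxidative removal of the N-aryl group [(NH4)2Ce(NO3)6 (tetravalent cerium), MeCN/H2O, 0 °C] would give (3S)-4-methoxy-3-[(trimethylsilyl)ethynyl]-2,3-dihydro-1H-isoindol-1-one F7, and brief K2CO3/MeOH at 0 °C would remove the C-silyl group and rejoin the route at 17.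

**Further compounds**

F1 | step 9 | 3-ethoxy-4-(3-methylbut-2-en-1-yl)cyclobut-2-en-1-one (racemic) | CCOC1=CC(=O)C1CC=C(C)C
F2 | step 9 | 3-methyl-4-(3-methylbut-2-en-1-yl)cyclobut-2-en-1-one (racemic) | CC1=CC(=O)C1CC=C(C)C
F3 | step 9 | (3S)-3-{2-hydroxy-4-methyl-3-(3-methylbut-2-en-1-yl)-6-[(triisopropylsilyl)oxy]phenyl}-4-methoxy-2-(triisopropylsilyl)-2,3-dihydro-1H-isoindol-1-one | COc1cccc2c1[C@@H](c1c(O)c(CC=C(C)C)c(C)cc1O[Si](C(C)C)(C(C)C)C(C)C)N([Si](C(C)C)(C(C)C)C(C)C)C2=O
F4 | step 8 | methyl 2-[(1R)-3-ethoxy-1-{[(S)-tert-butylsulfinyl]amino}prop-2-yn-1-yl]-3-methoxybenzoate | COC(=O)c1cccc(OC)c1[C@@H](C#COCC)N[S@@](=O)C(C)(C)C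
F5 | step 8 | methyl 2-[(S)-{[(S)-tert-butylsulfinyl]amino}[2-ethoxy-4-methyl-5,5-bis(3-methylbut-2-en-1-yl)-6-oxocyclohexa-1,3-dien-1-yl]methyl]-3-methoxybenzoate | COC(=O)c1cccc(OC)c1[C@@H](C1=C(OCC)C=C(C)C(CC=C(C)C)(CC=C(C)C)C1=O)N[S@@](=O)C(C)(C)C
F6 | step 6 | (3S)-4-methoxy-2-(4-methoxyphenyl)-3-[(trimethylsilyl)ethynyl]-2,3-dihydro-1H-isoindol-1-one | COc1cccc2c1[C@@H](C#C[Si](C)(C)C)N(c1ccc(OC)cc1)C2=O
F7 | step 6 | (3S)-4-methoxy-3-[(trimethylsilyl)ethynyl]-2,3-dihydro-1H-isoindol-1-one | COc1cccc2c1[C@@H](C#C[Si](C)(C)C)NC2=O
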